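The cyclopentane ring is disconnected at C9–C1 and C8–CH3. Around C8–C9–C5 the substituents alternate faces (CH3 α, CH2OH β, side chain α) beside the C7 oxygen, so the ring maps onto a 4-silyloxycyclopent-2-enone (carbonyl = C7) after two consecutive anti additions. The key step adds a silylmethyl Grignard reagent (a masked CH2OH) to (R)-4-(tert-butyldimethylsilyloxy)cyclopent-2-enone under copper catalysis and methylates the enolate with iodomethane, giving the all-trans 2-methyl-3-(silylmethyl)-4-silyloxycyclopentanone. The silyloxy group then leaves, malonate adds anti to C9, a trans-fused lactone tells C3 from C11, and two acetal-masked (S)-dialdehyde acids are esterified on last.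

Key step: step 2

Remarks
- Atom labels: ring C5 (side chain), C6 (CH2), C7 (O7), C8 (CH3), C9 (C1H2–O1); side-chain C4 carries C3H2–O3 and C11H2–O11. A ring substituent is β on the face of the C9 CH2 group and α on the other face. The target is 5α, 7β, 8α, 9β with C4 (S), and both acyl groups are (3S,4E)-4-formyl-3-(2-oxoethyl)hex-4-enoyl.
- The (R)-enone is the enantiomer that maps onto the target: its carbinol carbon becomes C5 and relays its configuration to C9, C8 and, after elimination, back to C5.
- Both enantiomers of the prolinol silyl ether and of the CBS catalyst, diallyl malonate and benzyl 2,2,2-trichloroacetimidate are taken as purchasable. TBS = tert-butyldimethylsilyl.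

**Core (steps 1–11)**

Step 1
Reactants: 1 (chloromethyl)dimethyl(propan-2-yloxy)silane
Product: 2 {[dimethyl(propan-2-yloxy)silyl]methyl}magnesium chloride (THF solution)
Conditions: Mg turnings, BrCH2CH2Br (cat.), THF, reflux, then rt
Reagents that add atoms: magnesium, [Mg]
Why: Grignard formation by magnesium insertion into the primary C–Cl bond, which the alkoxysilane tolerates, gives a hydroxymethyl anion equivalent.

Step 2
Reactants: 3 (R)-4-(tert-butyldimethylsilyloxy)cyclopent-2-en-1-one; 2 {[dimethyl(propan-2-yloxy)silyl]methyl}magnesium chloride; 4 iodomethane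
Product: 7 (2R,3R,4R)-4-(tert-butyldimethylsilyloxy)-3-{[dimethyl(propan-2-yloxy)silyl]methyl}-2-methylcyclopentan-1-one (all-trans), via silyl enol ether 5 (not isolated), via lithium enolate 6 (not isolated)
Conditions: 2 (1.3 equiv), CuBr·SMe2 (10 mol%), Me3SiCl, THF, −78 °C; Et3N, pentane, filter, concentrate; MeLi, THF, 0 °C; then 4 (5 equiv), DMPU, −78 → −30 °C
Reagents that add atoms: none
Why: The Grignard reagent and catalytic CuBr·SMe2 give a monovalent-copper silylmethyl species that adds 1,4 to the enone on the face opposite the C5 silyloxy group, and Me3SiCl traps the enolate as silyl enol ether 5; MeLi then cleaves the Si–O bond to the regiodefined lithium enolate 6, which is methylated by SN2 attack on iodomethane. The closest known reaction type is the three-component coupling (conjugate addition followed by enolate alkylation) on 4-silyloxycyclopent-2-enones, with a silylmethyl Grignard reagent as hydroxymethyl anion equivalent. No ring is closed. C9 is set by the C5 stereocentre (addition anti to the OTBS group) and C8 by the new C9 substituent (methylation anti to CH2Si), so 7 is all-trans. The step needs both facial selectivities and an enolate that keeps its position: aprotic release of 6 from 5, excess iodomethane and DMPU at low temperature should let methylation outrun proton transfer to the C6 enolate, which would expel the silyloxy group.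

Step 3
Reactants: 7 all-trans ketone; 8 dibenzyl malonate
Product: 10 dibenzyl 2-[cyclopentanone side chain]malonate: cyclopentanone (C7=O) with 8α-CH3, 9β-CH2SiMe2(OiPr) and 5α-CH(CO2Bn)2, all-trans, via enone 9 (not isolated)
Conditions: 8 (1.5 equiv), DBU (1.5 equiv), MeCN, 0 °C → rt
Reagents that add atoms: none
Why: DBU removes a C6 proton and the C5 silanolate is expelled (E1cB) to give enone 9, which is trapped in the same flask by Michael addition of the malonate at C5 on the face opposite the C9 CH2Si group, so the new C5 centre is α and trans to C9, while C8 stays in its thermodynamically preferred trans arrangement.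

Step 4
Reactants: 10 Michael adduct
Product: 12 benzyl 7-methyl-3,6-dioxooctahydrocyclopenta[c]pyran-4-carboxylate (trans-fused keto lactone; lactone C=O = C11, ester carbon = C3, ester equatorial with H4 anti to H5, 8α-CH3), via hydroxymethyl malonate 11 (not isolated)
Conditions: KHF2, 30% H2O2, DMF, rt; Na2S2O3 work-up; then DBU (0.2 equiv), toluene, 40 °C
Reagents that add atoms: hydrogen peroxide, OO
Why: Tamao oxidation replaces the C1–Si bond by C1–OH, and the new hydroxyl closes a trans-fused δ-lactone onto one benzyl ester (lactonisation); under DBU the acidic C4–H equilibrates, which should favour the epimer with the remaining ester equatorial, and this fixes C4 with the lactone carbonyl as C11 and the ester carbon as C3.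

Step 5
Reactants: 12 keto lactone
Product: 13 benzyl 6β-hydroxy-7α-methyl-3-oxooctahydrocyclopenta[c]pyran-4-carboxylate (C7–OH β, trans to C8–CH3; otherwise as 12)
Conditions: (S)-2-methyl-CBS-oxazaborolidine (20 mol%), BH3·SMe2, THF, −20 °C
Reagents that add atoms: none
Why: Corey–Bakshi–Shibata reduction: the ketone should bind the catalyst boron through the lone pair on the unbranched C6 side, so the (S)-catalyst delivers hydride to the α face and the C7 hydroxyl ends up β (C7 R), and since the trans-fused bicycle has little facial bias of its own the reagent should decide.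

Step 6
Reactants: 13 hydroxy lactone benzyl ester
Product: 14 6β-hydroxy-7α-methyl-3-oxooctahydrocyclopenta[c]pyran-4-carboxylic acid
Conditions: H2 (1 atm), Pd/C, EtOAc, rt
Reagents that add atoms: none
Why: Hydrogenolysis cleaves the benzyl ester to the acid without touching lactone or alcohol, and working at room temperature avoids decarboxylation of the α-carboxy lactone while the ring keeps C4 in its favoured configuration.

Step 7
Reactants: 14 hydroxy lactone acid
Product: 15 6β-hydroxy-4-(hydroxymethyl)-7α-methylhexahydrocyclopenta[c]pyran-3(1H)-one (C3 now CH2OH)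
Conditions: BH3·SMe2, THF, 0 °C; MeOH
Reagents that add atoms: none
Why: Borane reduces the carboxylic acid chemoselectively over the lactone (acyloxyborane pathway) under non-basic conditions, after which C4 is no longer doubly activated and is configurationally stable.

Step 8
Reactants: 15 diol lactone
Product: 16 6β-(benzyloxy)-4-[(benzyloxy)methyl]-7α-methylhexahydrocyclopenta[c]pyran-3(1H)-one
Conditions: BnOC(=NH)CCl3, TfOH (cat.), CH2Cl2/cyclohexane, 0 °C → rt
Reagents that add atoms: benzyl 2,2,2-trichloroacetimidate, N=C(OCc1ccccc1)C(Cl)(Cl)Cl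
Why: Acid-catalysed benzylation with the trichloroacetimidate, free of base and therefore of β-elimination or epimerisation of the β-hydroxy lactone, protects O3 and O7 as ethers that survive hydride.

Step 9
Reactants: 16 bis-benzyl ether lactone
Product: 17 (2S)-3-(benzyloxy)-2-[4β-(benzyloxy)-2β-(hydroxymethyl)-3α-methylcyclopent-1α-yl]propan-1-ol (O1–H and O11–H free)
Conditions: LiAlH4, THF, 0 °C
Reagents that add atoms: none
Why: Hydride reduction of the lactone releases O1–H and O11–H together, the two hydroxyls that stay free in the target, without touching C4.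

Step 10
Reactants: 17 diol
Product: 18 bis-TBS ether of 17 (O1 and O11 silylated, O3 and O7 benzylated)
Conditions: TBSCl, imidazole, DMF, 0 °C → rt
Reagents that add atoms: tert-butyldimethylsilyl chloride, CC(C)(C)[Si](C)(C)Cl
Why: Silylation of the two primary alcohols protects O1 and O11 with groups that are removed in the final acid step.

Step 11
Reactants: 18 bis-benzyl bis-silyl ether
Product: 19 core diol: O3–H and O7–H free, O1 and O11 as TBS ethers, configuration of the target at C4, C5, C7, C8, C9
Conditions: H2 (1 atm), Pd(OH)2/C, EtOAc, rt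
Reagents that add atoms: none
Why: Hydrogenolysis of both benzyl ethers frees O3–H and O7–H, while the silyl ethers are stable under neutral conditions in ethyl acetate.

**Acid fragment (steps 12–16)**

Step 12
Reactants: 20 (E)-but-2-enal (crotonaldehyde)
Product: 21 (Z)-2-iodobut-2-enal
Conditions: I2, K2CO3, DMAP (cat.), THF/H2O, rt, dark
Reagents that add atoms: iodine, II
Why: α-Iodination of the enal by conjugate addition of DMAP, iodination of the enolate and elimination (Morita–Baylis–Hillman-type pathway) gives the thermodynamically preferred Z iodide with CH3 trans to CHO, the geometry of the target ethylidene aldehyde.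

Step 13
Reactants: 21 (Z)-2-iodobut-2-enal
Product: 22 (Z)-1,1-diethoxy-2-iodobut-2-ene
Conditions: HC(OEt)3, EtOH, TsOH·H2O (cat.), rt
Reagents that add atoms: triethyl orthoformate, CCOC(OCC)OCC; ethanol, CCO
Why: Acid-catalysed acetalisation with the orthoformate as water scavenger masks the aldehyde so that only the vinyl iodide reacts in the coupling.

Step 14
Reactants: 22 iodo acetal; 23 acrolein
Product: 24 (2E,4E)-4-(diethoxymethyl)hexa-2,4-dienal
Conditions: 23 (3 equiv), Pd(OAc)2 (5 mol%), n-Bu4NCl, NaHCO3, DMF, 40 °C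
Reagents that add atoms: none
Why: Mizoroki–Heck reaction: zerovalent palladium formed in the flask inserts into the C–I bond with retention of alkene geometry, and syn insertion of acrolein with syn β-hydride elimination gives the new E double bond.

Step 15
Reactants: 24 dienal; 25 diallyl malonate
Product: 27 diallyl 2-[(3S,4E)-1,1-diethoxy-4-(diethoxymethyl)hex-4-en-3-yl]malonate, via aldehyde 26 (not isolated)
Conditions: 25 (1.5 equiv), (R)-α,α-diphenylprolinol trimethylsilyl ether (10 mol%), EtOH, 0 °C → rt; then HC(OEt)3, TsOH·H2O (20 mol%), rt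
Reagents that add atoms: triethyl orthoformate, CCOC(OCC)OCC; ethanol, CCO
Why: Iminium-catalysed Michael addition: the amine forms the (E)-iminium ion of 24, whose face on the side of the CPh2(OSiMe3) group is blocked, so with the (R)-catalyst the malonate should add to C3 from the open face and set the (S) centre, and the aldehyde is acetalised in the same flask before retro-Michael reaction or cyclisation can occur.

Step 16
Reactants: 27 diallyl malonate bis-acetal
Product: 29 (3S,4E)-3-(2,2-diethoxyethyl)-4-(diethoxymethyl)hex-4-enoic acid, via malonic acid 28 (not isolated)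
Conditions: Pd(OAc)2 (5 mol%), PPh3 (20 mol%), HCO2H, Et3N, 1,4-dioxane, 100 °C
Reagents that add atoms: none
Why: Tsuji–Trost-type deallylation: zerovalent palladium ionises both allyl esters, formate reduces the π-allyl complexes to propene, and the substituted malonic acid loses CO2 at the reaction temperature, while the buffered medium leaves the acetals intact and the β stereocentre is not involved.

**Union (steps 17–18)**

Step 17
Reactants: 19 core diol; 29 acetal acid (2.4 equiv)
Product: 30 protected diester: 19 acylated at O3 and O7 with the acyl group of 29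
Conditions: 29 (2.4 equiv), DIC, DMAP, CH2Cl2, 0 °C → rt
Reagents that add atoms: none
Why: Steglich esterification through the O-acylisourea and the acylpyridinium ion acylates the primary O3–H and the secondary O7–H; the stereocentre of 29 is β to the carboxyl group and cannot epimerise, and acetals and silyl ethers tolerate the neutral conditions.

Step 18
Reactants: 30 protected diester
Product: 31 target CNP0192766.1
Conditions: 1 M aq. HCl/THF (1:4), 0 °C → rt
Reagents that add atoms: water, O
Why: Aqueous acid hydrolyses the four diethyl acetals to the aldehydes and cleaves both primary silyl ethers while the esters and the E-enals survive, and the short exposure at or below room temperature should avoid O3 to O11 acyl migration.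

**Compound list**

1 | (chloromethyl)dimethyl(propan-2-yloxy)silane | CC(C)O[Si](C)(C)CCl | starting material
2 | {[dimethyl(propan-2-yloxy)silyl]methyl}magnesium chloride | CC(C)O[Si](C)(C)C[Mg]Cl | intermediate
3 | (R)-4-(tert-butyldimethylsilyloxy)cyclopent-2-en-1-one | CC(C)(C)[Si](C)(C)O[C@@H]1CC(=O)C=C1 | starting material
4 | iodomethane | CI | starting material
5 | tert-butyl{[(1R,2R)-2-{[dimethyl(propan-2-yloxy)silyl]methyl}-4-(trimethylsilyloxy)cyclopent-3-en-1-yl]oxy}dimethylsilane (trans silyl enol ether) | CC(C)(C)[Si](C)(C)O[C@@H]1CC(O[Si](C)(C)C)=C[C@H]1C[Si](C)(C)OC(C)C | intermediate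
6 | lithium (3R,4R)-4-(tert-butyldimethylsilyloxy)-3-{[dimethyl(propan-2-yloxy)silyl]methyl}cyclopent-1-en-1-olate | CC(C)(C)[Si](C)(C)O[C@@H]1CC(O[Li])=C[C@H]1C[Si](C)(C)OC(C)C | intermediate
7 | (2R,3R,4R)-4-(tert-butyldimethylsilyloxy)-3-{[dimethyl(propan-2-yloxy)silyl]methyl}-2-methylcyclopentan-1-one (all-trans) | CC(C)(C)[Si](C)(C)O[C@@H]1CC(=O)[C@H](C)[C@H]1C[Si](C)(C)OC(C)C | intermediate
8 | dibenzyl malonate | O=C(CC(=O)OCc1ccccc1)OCc1ccccc1 | starting material
9 | (4S,5R)-4-{[dimethyl(propan-2-yloxy)silyl]methyl}-5-methylcyclopent-2-en-1-one (trans) | C1=CC(=O)[C@H](C)[C@H]1C[Si](C)(C)OC(C)C | intermediate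
10 | dibenzyl 2-[2β-{[dimethyl(propan-2-yloxy)silyl]methyl}-3α-methyl-4-oxocyclopent-1α-yl]malonate (all-trans) | O=C(OCc1ccccc1)C(C(=O)OCc1ccccc1)[C@@H]1CC(=O)[C@H](C)[C@H]1C[Si](C)(C)OC(C)C | intermediate
11 | dibenzyl 2-[2β-(hydroxymethyl)-3α-methyl-4-oxocyclopent-1α-yl]malonate | O=C(OCc1ccccc1)C(C(=O)OCc1ccccc1)[C@@H]1CC(=O)[C@H](C)[C@H]1CO | intermediate
12 | benzyl 7α-methyl-3,6-dioxooctahydrocyclopenta[c]pyran-4-carboxylate, trans-fused, ester equatorial (H4 anti to H4a) | O=C(OCc1ccccc1)[C@H](C(=O)O2)[C@@H]1CC(=O)[C@H](C)[C@H]1C2 | intermediate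
13 | benzyl 6β-hydroxy-7α-methyl-3-oxooctahydrocyclopenta[c]pyran-4-carboxylate (ring fusion and C4 as 12) | O=C(OCc1ccccc1)[C@H](C(=O)O2)[C@@H]1C[C@@H](O)[C@H](C)[C@H]1C2 | intermediate
14 | 6β-hydroxy-7α-methyl-3-oxooctahydrocyclopenta[c]pyran-4-carboxylic acid (as 13) | OC(=O)[C@H](C(=O)O2)[C@@H]1C[C@@H](O)[C@H](C)[C@H]1C2 | intermediate
15 | 6β-hydroxy-4-(hydroxymethyl)-7α-methylhexahydrocyclopenta[c]pyran-3(1H)-one (as 13) | OC[C@H](C(=O)O2)[C@@H]1C[C@@H](O)[C@H](C)[C@H]1C2 | intermediate
16 | 6β-(benzyloxy)-4-[(benzyloxy)methyl]-7α-methylhexahydrocyclopenta[c]pyran-3(1H)-one (as 13) | C(c1ccccc1)OC[C@H](C(=O)O2)[C@@H]1C[C@@H](OCc3ccccc3)[C@H](C)[C@H]1C2 | intermediate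
17 | (2S)-3-(benzyloxy)-2-[4β-(benzyloxy)-2β-(hydroxymethyl)-3α-methylcyclopent-1α-yl]propan-1-ol | C(c1ccccc1)OC[C@H](CO)[C@@H]1C[C@@H](OCc2ccccc2)[C@H](C)[C@H]1CO | intermediate
18 | bis(tert-butyldimethylsilyl) ether of 17 at O1 and O11 | C(c1ccccc1)OC[C@H](CO[Si](C)(C)C(C)(C)C)[C@@H]1C[C@@H](OCc2ccccc2)[C@H](C)[C@H]1CO[Si](C)(C)C(C)(C)C | intermediate
19 | core diol: 3-(tert-butyldimethylsilyloxy)-2-[2β-(tert-butyldimethylsilyloxymethyl)-4β-hydroxy-3α-methylcyclopent-1α-yl]propan-1-ol, C4 as in the target | OC[C@H](CO[Si](C)(C)C(C)(C)C)[C@@H]1C[C@@H](O)[C@H](C)[C@H]1CO[Si](C)(C)C(C)(C)C | intermediate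
20 | (E)-but-2-enal | C/C=C/C=O | starting material
21 | (Z)-2-iodobut-2-enal | C/C=C(\I)C=O | intermediate
22 | (Z)-1,1-diethoxy-2-iodobut-2-ene | C/C=C(\I)C(OCC)OCC | intermediate
23 | acrolein | C=CC=O | starting material
24 | (2E,4E)-4-(diethoxymethyl)hexa-2,4-dienal | C/C=C(/C(OCC)OCC)\C=C\C=O | intermediate
25 | diallyl malonate | C=CCOC(=O)CC(=O)OCC=C | starting material
26 | diallyl 2-[(3S,4E)-4-(diethoxymethyl)-1-oxohex-4-en-3-yl]malonate | C/C=C(/C(OCC)OCC)[C@@H](CC=O)C(C(=O)OCC=C)C(=O)OCC=C | intermediate
27 | diallyl 2-[(3S,4E)-1,1-diethoxy-4-(diethoxymethyl)hex-4-en-3-yl]malonate | C/C=C(/C(OCC)OCC)[C@@H](CC(OCC)OCC)C(C(=O)OCC=C)C(=O)OCC=C | intermediate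
28 | 2-[(3S,4E)-1,1-diethoxy-4-(diethoxymethyl)hex-4-en-3-yl]malonic acid | C/C=C(/C(OCC)OCC)[C@@H](CC(OCC)OCC)C(C(=O)O)C(=O)O | intermediate
29 | (3S,4E)-3-(2,2-diethoxyethyl)-4-(diethoxymethyl)hex-4-enoic acid | C/C=C(/C(OCC)OCC)[C@@H](CC(OCC)OCC)CC(=O)O | intermediate
30 | protected diester: 19 esterified at O3 and O7 with the acyl group of 29 | C/C=C(/C(OCC)OCC)[C@@H](CC(OCC)OCC)CC(=O)OC[C@H](CO[Si](C)(C)C(C)(C)C)[C@@H]1C[C@@H](OC(=O)C[C@H](CC(OCC)OCC)/C(C(OCC)OCC)=C\C)[C@H](C)[C@H]1CO[Si](C)(C)C(C)(C)C | intermediate
31 | CNP0192766.1 | C/C=C(/C=O)[C@@H](CC=O)CC(=O)OC[C@H](CO)[C@@H]1C[C@@H](OC(=O)C[C@H](CC=O)/C(C=O)=C\C)[C@H](C)[C@H]1CO | target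

**Totals**

Total step count: 18. Longest linear sequence: 13 (steps 1–11, 17, 18).

**Steps most likely to fail**

1. Step 2. Proton transfer between the methylated ketone and unreacted enolate can move the enolate to C6, from where the silyloxy group is expelled, and can lead to over-methylation. Fallback, setting out from 3 and returning at 7: α-iodination of 3 (I2, pyridine, CH2Cl2) gives (R)-4-(tert-butyldimethylsilyloxy)-2-iodocyclopent-2-en-1-one F1. Stille methylation (Me4Sn, Pd2(dba)3, AsPh3, CuI, NMP) gives (R)-4-(tert-butyldimethylsilyloxy)-2-methylcyclopent-2-en-1-one F2, so the methyl group is in place before any enolate is formed. CuBr·SMe2-catalysed addition of 2 with a cold NH4Cl quench then needs no alkylation and gives 7 together with its C8 epimer F3. Both go forward, because C8 equilibrates to the trans arrangement under the DBU of step 3.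

2. Step 4. The equilibrium between the two C4 epimers of the lactone may not discriminate enough, and the base may open the ring by retro-Michael reaction. Fallback, setting out from 11 and returning at 19: crude 11 is silylated at O1 before it lactonises (TBSCl, imidazole) to the silyl ether F4. Reduction as in step 5 gives the C7 β-alcohol F5. LiAlH4 reduces both benzyl esters to the propane-1,3-diol F6, in which C4 is not yet stereogenic. A lipase (Candida antarctica lipase B or Burkholderia cepacia lipase, vinyl acetate, or the complementary hydrolysis of the diacetate) acetylates one of the two diastereotopic CH2OH groups and is chosen to give the O3 monoacetate F7. Silylation of O11 gives the acetate bis-silyl ether F8, and K2CO3/MeOH gives 19. C4 then rests on enzyme recognition instead of a conformational equilibrium, and steps 6–11 are bypassed.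

3. Step 5. Hydride delivery may show poor facial selectivity, because the two α-carbons of the ketone differ only by one methyl group. Fallback, setting out from 12 and returning at 13: K[HB(s-Bu)3] (THF, −78 °C) should attack anti to the C8 methyl and give the C7 α-alcohol F9. Mitsunobu reaction with chloroacetic acid (PPh3, DIAD) inverts C7 to the β-chloroacetate F10. Thiourea/NaHCO3 in EtOH removes the chloroacetyl group without touching the lactone or the benzyl ester and gives 13.

Further compounds

F1 | step 2 | (R)-4-(tert-butyldimethylsilyloxy)-2-iodocyclopent-2-en-1-one | CC(C)(C)[Si](C)(C)O[C@@H]1CC(=O)C(I)=C1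
F2 | step 2 | (R)-4-(tert-butyldimethylsilyloxy)-2-methylcyclopent-2-en-1-one | CC(C)(C)[Si](C)(C)O[C@@H]1CC(=O)C(C)=C1
F3 | step 2 | (2S,3R,4R)-4-(tert-butyldimethylsilyloxy)-3-{[dimethyl(propan-2-yloxy)silyl]methyl}-2-methylcyclopentan-1-one (C8 epimer of 7) | CC(C)(C)[Si](C)(C)O[C@@H]1CC(=O)[C@@H](C)[C@H]1C[Si](C)(C)OC(C)C
F4 | step 4 | dibenzyl 2-[2β-(tert-butyldimethylsilyloxymethyl)-3α-methyl-4-oxocyclopent-1α-yl]malonate | O=C(OCc1ccccc1)C(C(=O)OCc1ccccc1)[C@@H]1CC(=O)[C@H](C)[C@H]1CO[Si](C)(C)C(C)(C)C
F5 | step 4 | dibenzyl 2-[2β-(tert-butyldimethylsilyloxymethyl)-4β-hydroxy-3α-methylcyclopent-1α-yl]malonate | O=C(OCc1ccccc1)C(C(=O)OCc1ccccc1)[C@@H]1C[C@@H](O)[C@H](C)[C@H]1CO[Si](C)(C)C(C)(C)C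
F6 | step 4 | 2-[2β-(tert-butyldimethylsilyloxymethyl)-4β-hydroxy-3α-methylcyclopent-1α-yl]propane-1,3-diol | OCC(CO)[C@@H]1C[C@@H](O)[C@H](C)[C@H]1CO[Si](C)(C)C(C)(C)C
F7 | step 4 | O3 monoacetate of F6, C4 as in the target | CC(=O)OC[C@H](CO)[C@@H]1C[C@@H](O)[C@H](C)[C@H]1CO[Si](C)(C)C(C)(C)C
F8 | step 4 | O3 acetate of 19 | CC(=O)OC[C@H](CO[Si](C)(C)C(C)(C)C)[C@@H]1C[C@@H](O)[C@H](C)[C@H]1CO[Si](C)(C)C(C)(C)C
F9 | step 5 | benzyl 6α-hydroxy-7α-methyl-3-oxooctahydrocyclopenta[c]pyran-4-carboxylate (C7 epimer of 13) | O=C(OCc1ccccc1)[C@H](C(=O)O2)[C@@H]1C[C@H](O)[C@H](C)[C@H]1C2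
F10 | step 5 | benzyl 6β-(chloroacetoxy)-7α-methyl-3-oxooctahydrocyclopenta[c]pyran-4-carboxylate | O=C(OCc1ccccc1)[C@H](C(=O)O2)[C@@H]1C[C@@H](OC(=O)CCl)[C@H](C)[C@H]1C2
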